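**Retrosynthetic overview**
1. The target is the C7 mono-acetate of a macrocyclic 7,12-diol; the tertiary C12 hydroxyl stays free.
2. The diol comes from an acyclic (R,R,R,R)-diepoxide carrying an alkenyl boronate and an alkenyl bromide. In one flask, an acid-triggered diepoxide-to-oxolane cascade forms the cis-2,5-oxolane first, then Suzuki–Miyaura closure of the C2–C3 diene bond forms the 14-membered carbocycle.
3. The diepoxide comes from Shi epoxidation of an E,E-1,5-diene; the E-alkenyl boronate comes from a terminal alkyne by copper-catalysed methylboration after the epoxidation.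
4. The chain is assembled at C13–C14 by allylbarium coupling of a geranyl-derived allylic chloride with a Z-bromoallyl bromide (from propargyl alcohol carbomagnesiation), and at C5–C6 by propargylation of geranyl bromide.

Assumption: positions are cited in cembrane numbering (C1 = isopropyl-bearing alkene carbon, C7 = acetoxy carbon, C8 and C11 = ether carbons, C12 = carbinol carbon); the target is 1E,3E,7R,8S,11R,12S.

**Step 1**
Reactants: 1 prop-2-yn-1-ol; 2 isopropylmagnesium chloride
Product: 4 (2Z)-3-bromo-2-(propan-2-yl)prop-2-en-1-ol, via magnesium chelate 3 (not isolated)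
Conditions: 2 (2.5 equiv), CuI (10 mol%), THF, −10 °C to rt; then NBS, −78 to 0 °C; aq. NH4Cl
Reagents that add atoms: N-bromosuccinimide, BrN1C(=O)CCC1=O
Why: Duboudin copper-catalysed anti-carbomagnesiation of the propargylic alkoxide puts isopropyl on the internal carbon and magnesium on the terminal carbon cis to CH2O in a five-membered chelate, so bromination with retention gives only the Z-bromoalkene (Br cis to CH2OH), the geometry later needed at C1=C2.

**Step 2**
Reactants: 4 (2Z)-3-bromo-2-(propan-2-yl)prop-2-en-1-ol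
Product: 5 (1Z)-1-bromo-2-(bromomethyl)-3-methylbut-1-ene
Conditions: CBr4, PPh3, CH2Cl2, 0 °C
Reagents that add atoms: tetrabromomethane, BrC(Br)(Br)Br
Why: Appel bromination is an SN2 displacement at the primary allylic carbon under neutral conditions, so the alkenyl bromide and its geometry are untouched.

**Step 3**
Reactants: 6 geranyl bromide [(2E)-1-bromo-3,7-dimethylocta-2,6-diene]; 7 1-(trimethylsilyl)propyne
Product: 9 trimethyl[(5E)-6,10-dimethylundeca-5,9-dien-1-yn-1-yl]silane, via 3-lithio-1-(trimethylsilyl)propyne 8 (not isolated)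
Conditions: 7, nBuLi, THF, −78 to −20 °C; then 6, −78 °C to rt
Reagents that add atoms: none
Why: lithiated 1-(trimethylsilyl)propyne reacts at its propargylic carbon with the primary allylic bromide by direct SN2 (no allyl or allenyl transposition), forming C5–C6 while the E alkene of geranyl is retained.

**Step 4**
Reactants: 9 trimethyl[(5E)-6,10-dimethylundeca-5,9-dien-1-yn-1-yl]silane
Product: 10 (2E,6E)-2,6-dimethyl-11-(trimethylsilyl)undeca-2,6-dien-10-yn-1-ol
Conditions: SeO2 (0.2 equiv), tBuOOH (3 equiv), salicylic acid (0.1 equiv), CH2Cl2, rt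
Reagents that add atoms: tert-butyl hydroperoxide, CC(C)(C)OO
Why: Sharpless SeO2/tBuOOH allylic oxidation (ene reaction then 2,3-sigmatropic shift) oxidises the terminal gem-dimethyl alkene fastest and only at its E-methyl group, giving the E-allylic alcohol at C13.

**Step 5**
Reactants: 10 (2E,6E)-2,6-dimethyl-11-(trimethylsilyl)undeca-2,6-dien-10-yn-1-ol
Product: 11 [(5E,9E)-11-chloro-6,10-dimethylundeca-5,9-dien-1-yn-1-yl]trimethylsilane
Conditions: PPh3, CCl4, reflux
Reagents that add atoms: tetrachloromethane, ClC(Cl)(Cl)Cl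
Why: Appel chlorination of a primary allylic alcohol proceeds by SN2 without allylic transposition or E/Z loss (as for geraniol to geranyl chloride), and the silylalkyne is inert.

**Step 6**
Reactants: 11 [(5E,9E)-11-chloro-6,10-dimethylundeca-5,9-dien-1-yn-1-yl]trimethylsilane; 5 (1Z)-1-bromo-2-(bromomethyl)-3-methylbut-1-ene
Product: 13 [(5E,9E,13E)-14-bromo-6,10-dimethyl-13-(propan-2-yl)tetradeca-5,9,13-trien-1-yn-1-yl]trimethylsilane, via allylbarium chloride 12 (not isolated)
Conditions: BaI2, lithium biphenylide (2 equiv), THF, rt; then 11, −78 °C; then 5, −78 °C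
Reagents that add atoms: none
Why: Yamamoto allylbarium coupling: the allylbarium formed at −78 °C keeps its E geometry and attacks the primary allylic bromide α to α (head to head) faster than anything happens at the alkenyl bromide or silylalkyne, so C13–C14 forms with both alkene geometries retained.

**Step 7**
Reactants: 13 [(5E,9E,13E)-14-bromo-6,10-dimethyl-13-(propan-2-yl)tetradeca-5,9,13-trien-1-yn-1-yl]trimethylsilane
Product: 14 (5E,9E,13E)-14-bromo-6,10-dimethyl-13-(propan-2-yl)tetradeca-5,9,13-trien-1-yne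
Conditions: K2CO3 (cat.), MeOH, rt
Reagents that add atoms: none
Why: methoxide-mediated protodesilylation of the alkynylsilane is selective because the C(sp)–Si bond is the only base-labile group present.

**Step 8**
Reactants: 14 (5E,9E,13E)-14-bromo-6,10-dimethyl-13-(propan-2-yl)tetradeca-5,9,13-trien-1-yne
Product: 15 (2R,3R)-3-(but-3-yn-1-yl)-2-methyl-2-{2-[(2R,3R)-3-[(3E)-4-bromo-3-(propan-2-yl)but-3-en-1-yl]-3-methyloxiran-2-yl]ethyl}oxirane (7R,8R,11R,12R-diepoxide)
Conditions: 1,2:4,5-di-O-isopropylidene-β-D-erythro-2,3-hexodiulo-2,6-pyranose (0.6 equiv), KHSO5 (as 2KHSO5·KHSO4·K2SO4), K2CO3, Bu4NHSO4, MeCN/dimethoxymethane/aq. Na2B4O7 buffer (pH 10.5), 0 °C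
Reagents that add atoms: potassium peroxymonosulfate, [K+].[O-]S(=O)(=O)OO
Why: Shi asymmetric epoxidation: the dioxirane of the D-fructose-derived ketone attacks each electron-rich E-trisubstituted alkene through the spiro transition state from the face that gives the R,R epoxide, setting C7, C8, C11 and C12 all R, while the alkyne and the electron-poor alkenyl bromide are not oxidised.

**Step 9**
Reactants: 15 (7R,8R,11R,12R)-diepoxy bromo-enyne
Product: 16 2-[(1E)-2-methyl-4-{(2R,3R)-3-methyl-3-[2-((2R,3R)-3-[(3E)-4-bromo-3-(propan-2-yl)but-3-en-1-yl]-3-methyloxiran-2-yl)ethyl]oxiran-2-yl}but-1-en-1-yl]-4,4,5,5-tetramethyl-1,3,2-dioxaborolane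
Conditions: CuCl (10 mol%), 4,5-bis(diphenylphosphino)-9,9-dimethylxanthene (10 mol%), NaOtBu, B2pin2, MeI, THF, rt
Reagents that add atoms: bis(pinacolato)diboron, CC1(C)OB(OC1(C)C)B1OC(C)(C)C(C)(C)O1; iodomethane, CI
Why: copper-catalysed carboboration: syn-borylcupration of the terminal alkyne places boron on the terminal carbon and the alkenylcopper is methylated by MeI with retention, giving the E-alkenyl boronate (B trans to C5); trisubstituted epoxides survive NaOtBu and the alkyne inserts into Cu–B far faster than the hindered alkenyl bromide reacts.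

**Step 10**
Reactants: 16 E-alkenyl boronate diepoxide
Product: 18 (1E,3E,7R,8S,11R,12S)-8,11-epoxycembra-1,3-diene-7,12-diol, via acyclic tetrahydrofuran diol 17 (not isolated)
Conditions: HClO4 (0.1 equiv), THF/H2O 10:1, 0 °C; then K3PO4, Pd(OAc)2 (10 mol%), 2-dicyclohexylphosphino-2′,6′-dimethoxybiphenyl (20 mol%), THF/H2O, 1 mM, 45 °C
Reagents that add atoms: water, O
Why: Proposed new method: a one-flask epoxide-opening cascade followed by Suzuki–Miyaura macrocyclisation; protonation of the 7,8-epoxide lets the 11,12-epoxide oxygen attack tertiary C8 in the 5-exo mode with inversion, water opens the resulting epoxonium ion at tertiary C12 with inversion, so the R,R,R,R diepoxide gives the cis-oxolane with 7R,8S,11R,12S, after which base and palladium close the C2–C3 bond with retention of both alkene geometries, the cis-oxolane acting as a turn element; the closest known reactions are acid-catalysed 1,5-diepoxide-to-tetrahydrofuran cascades and alkenyl–alkenyl Suzuki macrocyclisations.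

**Step 11**
Reactants: 18 (1E,3E,7R,8S,11R,12S)-8,11-epoxycembra-1,3-diene-7,12-diol
Product: 19 (1E,3E,7R,8S,11R,12S)-7-acetoxy-8,11-epoxycembra-1,3-dien-12-ol (CNP0199953.2)
Conditions: Ac2O, pyridine, 4-(dimethylamino)pyridine (cat.), CH2Cl2, rt
Reagents that add atoms: acetic anhydride, CC(=O)OC(C)=O
Why: nucleophile-catalysed acylation is selective for the secondary C7 hydroxyl because the tertiary C12 hydroxyl is too hindered to react at room temperature.

**Compound list**
1 | prop-2-yn-1-ol | C#CCO | starting material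
2 | isopropylmagnesium chloride | CC(C)[Mg]Cl | starting material
3 | chloromagnesium (2Z)-3-(chloromagnesio)-2-(propan-2-yl)prop-2-en-1-olate (magnesium chelate) | Cl[Mg]/C=C(\CO[Mg]Cl)C(C)C | intermediate
4 | (2Z)-3-bromo-2-(propan-2-yl)prop-2-en-1-ol | Br/C=C(\CO)C(C)C | intermediate
5 | (1Z)-1-bromo-2-(bromomethyl)-3-methylbut-1-ene | Br/C=C(\CBr)C(C)C | intermediate
6 | geranyl bromide, (2E)-1-bromo-3,7-dimethylocta-2,6-diene | CC(C)=CCC/C(C)=C/CBr | starting material
7 | 1-(trimethylsilyl)propyne | CC#C[Si](C)(C)C | starting material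
8 | 3-lithio-1-(trimethylsilyl)propyne | [Li]CC#C[Si](C)(C)C | intermediate
9 | trimethyl[(5E)-6,10-dimethylundeca-5,9-dien-1-yn-1-yl]silane | C[Si](C)(C)C#CCC/C=C(\C)CCC=C(C)C | intermediate
10 | (2E,6E)-2,6-dimethyl-11-(trimethylsilyl)undeca-2,6-dien-10-yn-1-ol | C[Si](C)(C)C#CCC/C=C(\C)CC/C=C(\C)CO | intermediate
11 | [(5E,9E)-11-chloro-6,10-dimethylundeca-5,9-dien-1-yn-1-yl]trimethylsilane | C[Si](C)(C)C#CCC/C=C(\C)CC/C=C(\C)CCl | intermediate
12 | (2E,6E)-2,6-dimethyl-11-(trimethylsilyl)undeca-2,6-dien-10-yn-1-ylbarium chloride (allylbarium chloride) | C[Si](C)(C)C#CCC/C=C(\C)CC/C=C(\C)C[Ba]Cl | intermediate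
13 | [(5E,9E,13E)-14-bromo-6,10-dimethyl-13-(propan-2-yl)tetradeca-5,9,13-trien-1-yn-1-yl]trimethylsilane | C[Si](C)(C)C#CCC/C=C(\C)CC/C=C(\C)CC/C(C(C)C)=C\Br | intermediate
14 | (5E,9E,13E)-14-bromo-6,10-dimethyl-13-(propan-2-yl)tetradeca-5,9,13-trien-1-yne | C#CCC/C=C(\C)CC/C=C(\C)CC/C(C(C)C)=C\Br | intermediate
15 | (2R,3R)-3-(but-3-yn-1-yl)-2-methyl-2-{2-[(2R,3R)-3-[(3E)-4-bromo-3-(propan-2-yl)but-3-en-1-yl]-3-methyloxiran-2-yl]ethyl}oxirane | C#CCC[C@H]1O[C@]1(C)CC[C@H]2O[C@]2(C)CC/C(C(C)C)=C\Br | intermediate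
16 | 2-[(1E)-2-methyl-4-{(2R,3R)-3-methyl-3-[2-((2R,3R)-3-[(3E)-4-bromo-3-(propan-2-yl)but-3-en-1-yl]-3-methyloxiran-2-yl)ethyl]oxiran-2-yl}but-1-en-1-yl]-4,4,5,5-tetramethyl-1,3,2-dioxaborolane | CC1(C)OB(OC1(C)C)/C=C(\C)CC[C@H]2O[C@]2(C)CC[C@H]3O[C@]3(C)CC/C(C(C)C)=C\Br | intermediate
17 | (1R,4E)-1-{(2S,5R)-5-[(2S,5E)-6-bromo-2-hydroxy-5-(propan-2-yl)hex-5-en-2-yl]-2-methyloxolan-2-yl}-4-methyl-5-(4,4,5,5-tetramethyl-1,3,2-dioxaborolan-2-yl)pent-4-en-1-ol | CC1(C)OB(OC1(C)C)/C=C(\C)CC[C@@H](O)[C@]2(C)CC[C@@H](O2)[C@@](C)(O)CC/C(C(C)C)=C\Br | intermediate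
18 | (1E,3E,7R,8S,11R,12S)-8,11-epoxycembra-1,3-diene-7,12-diol | O[C@@H]1CC/C(C)=C/C=C(/C(C)C)CC[C@](C)(O)[C@H]2CC[C@]1(C)O2 | intermediate
19 | (1E,3E,7R,8S,11R,12S)-7-acetoxy-8,11-epoxycembra-1,3-dien-12-ol (CNP0199953.2) | CC(=O)O[C@@H]1CC/C(C)=C/C=C(/C(C)C)CC[C@](C)(O)[C@H]2CC[C@]1(C)O2 | target

**Step count and risks**
Total: 11 steps. Longest linear sequence: 9 steps (6 and 7 to 19, steps 3–11). The route is a paper design; none of the steps has been run.

Most likely to fail, step 6. The allylbarium reagent must couple α to α and leave the alkenyl bromide of 5 alone. Fallback: from chloride 11, displacement with PhSO2Na in DMF gives the allylic sulfone trimethyl[(5E,9E)-6,10-dimethyl-11-(phenylsulfonyl)undeca-5,9-dien-1-yn-1-yl]silane F1. LiN(iPr)2 at −78 °C turns it into the α-lithio sulfone F2, which is alkylated at the allylic CH2Br of 5 to give the coupled sulfone F3 (both epimers at the sulfonyl carbon). Buffered Na(Hg) (Na2HPO4, MeOH, −20 °C) then cleaves the C–S bond and the route is rejoined at 13.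

Second, step 9. The copper boryl species could attack the alkenyl bromide, or give the wrong alkyne regiochemistry. Fallback: from alkyne 14, before any epoxide is present, Negishi carboalumination (Me3Al, Cp2ZrCl2 cat., CH2Cl2) gives the E-alkenylalane F4 and iodinolysis (I2, THF, −30 °C) gives the E-alkenyl iodide F5. Shi epoxidation under the conditions of step 8 gives the diepoxy iodide F6. Iodide-selective Miyaura borylation (PdCl2(dppf), KOAc, B2pin2, DMSO, 50 °C) returns to 16.

Third, step 10. Direct hydrolysis of one epoxide could compete with the epoxide-to-epoxide cascade and give the trans-oxolane diastereomer, or the ring closure could oligomerise. Fallback: from 16, run the Suzuki–Miyaura closure first (Pd(OAc)2, the same phosphine, K3PO4, THF/H2O, 1 mM, no acid) and isolate the macrocyclic diepoxide (1E,3E,7R,8R,11R,12R)-7,8:11,12-diepoxycembra-1,3-diene F7. Its two epoxides are held face to face across the ring, so the ether is then formed transannularly with Sc(OTf)3 (5 mol%) in wet THF at 0 °C, rejoining the route at 18.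

**Further compounds**
F1 | step 6 | trimethyl[(5E,9E)-6,10-dimethyl-11-(phenylsulfonyl)undeca-5,9-dien-1-yn-1-yl]silane | C[Si](C)(C)C#CCC/C=C(\C)CC/C=C(\C)CS(=O)(=O)c1ccccc1
F2 | step 6 | 11-lithio derivative of F1 (α-lithio sulfone) | C[Si](C)(C)C#CCC/C=C(\C)CC/C=C(\C)C([Li])S(=O)(=O)c1ccccc1
F3 | step 6 | [(5E,9E,13E)-14-bromo-6,10-dimethyl-11-(phenylsulfonyl)-13-(propan-2-yl)tetradeca-5,9,13-trien-1-yn-1-yl]trimethylsilane | C[Si](C)(C)C#CCC/C=C(\C)CC/C=C(\C)C(C/C(C(C)C)=C\Br)S(=O)(=O)c1ccccc1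
F4 | step 9 | dimethyl[(1E,5E,9E,13E)-14-bromo-2,6,10-trimethyl-13-(propan-2-yl)tetradeca-1,5,9,13-tetraen-1-yl]alane | C[Al](C)/C=C(\C)CC/C=C(\C)CC/C=C(\C)CC/C(C(C)C)=C\Br
F5 | step 9 | (1E,5E,9E,13E)-14-bromo-1-iodo-2,6,10-trimethyl-13-(propan-2-yl)tetradeca-1,5,9,13-tetraene | I/C=C(\C)CC/C=C(\C)CC/C=C(\C)CC/C(C(C)C)=C\Br
F6 | step 9 | (2R,3R)-3-[(3E)-4-iodo-3-methylbut-3-en-1-yl]-2-methyl-2-{2-[(2R,3R)-3-[(3E)-4-bromo-3-(propan-2-yl)but-3-en-1-yl]-3-methyloxiran-2-yl]ethyl}oxirane | I/C=C(\C)CC[C@H]1O[C@]1(C)CC[C@H]2O[C@]2(C)CC/C(C(C)C)=C\Br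
F7 | step 10 | (1E,3E,7R,8R,11R,12R)-7,8:11,12-diepoxycembra-1,3-diene | C1C/C(C)=C/C=C(/C(C)C)CC[C@@]2(C)O[C@@H]2CC[C@@]3(C)O[C@@H]31
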